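Readings and results were generated by integration on assumed constants; scatter was added.

At late times both earlier runs stand still, so I reckon the end of a flask and leave its course aside.

in all of them: substrate 23 mM; impurity 9.2 µM
- Friday's: reagent 46 mM; free catalyst 39 µM; temperature −30 °C; run made earlier
- Monday's: reagent 46 mM; free catalyst 62 µM; temperature −10 °C; run made earlier
- grey: reagent 46.0 mM; free catalyst 28 µM; temperature −10 °C; time 6.0 min
- blue: reagent 46.0 mM; free catalyst 28 µM; temperature −25 °C; time 6.0 min
- violet: reagent 46.0 mM; free catalyst 28 µM; temperature 5 °C; time 6.0 min

| run | time / min | product / % | substrate / % |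
|---|---|---|---|
| Friday's | 0.667 | 87.9 | 13.3 |
| Friday's | 1.33 | 95.2 | 3.6 |
| Friday's | 2.50 | 98.6 | 1.6 |
| Friday's | 5.00 | 97.1 | 0 |
| Friday's | 10.0 | 96.8 | 2.4 |
| Monday's | 0.667 | 79.4 | 18.3 |
| Monday's | 1.33 | 80.7 | 17.7 |
| Monday's | 2.00 | 82.4 | 17.5 |
| Monday's | 3.00 | 85.5 | 18.7 |
| Monday's | 4.00 | 84.6 | 17.3 |

(scatter of a reading: 1 percentage point)



- the flask with the highest amount of product, in percent of the substrate charged ("all alike" if they lie within 1.5 percentage points) (grey / blue / violet / all alike)
- final product, as a percentage of the substrate charged, in grey
- final product, as a percentage of the substrate charged, in blue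
- final product, as a percentage of the substrate charged, in violet

Monday's substrate stays near 17.9 % from 0.667 min to 4.00 min, while the balance leaves 59.0 % of the reagent. I take it that the catalyst stops working (deactivation), though an equilibrium could hold part of this, and then my figure is a floor. So I work with what is left. The reach of a flask is the logarithm of c(reagent) over c(substrate), each as a share of its charge. For a rate proportional to substrate, reagent and catalyst, reach grows with the catalyst summed over time and with the excess of reagent over substrate, here 23.0 mM. I assume that a dying catalyst gives a sum proportional to its usable part, the charge minus the impurity. Monday's reach of 1.19 on 52.8 µM makes 0.0226 µM⁻¹, the reach per µM of usable catalyst.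

Now the settings. Time should do little, since Monday reads 18.3 % at its first reading and 17.3 % at its last. Catalyst: grey has 18.8 µM usable at Monday's temperature, so its reach is 0.424, which the reagent balance turns into 51.4 % product. Temperature: Friday's last three readings leave 1.33 %, giving a reach per usable µM of 0.122 µM⁻¹, more than Monday's. Taking the logarithm of this quantity as a straight line in temperature, I interpolate between the two runs to 87.5 % for blue and extrapolate past Monday's, less surely, to 20.3 % for violet, so I expect blue highest.

The forecast also names blue, but at 93 % it puts blue higher than I do; it gives grey 52 % and violet 21 %, and says “Conversion is then set by a race”.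

Grey gives 62.3 %, blue 96.1 % and violet 21.9 %, so blue holds the most. Time does little: blue stands at 96.4 % after 60.0 min. Changing only the catalyst from Monday's charge to grey's takes the product from 82.9 % to 62.3 %.

    free catalyst → spent catalyst B (k = 0.300 s⁻¹, Ea = 72.0 kJ mol⁻¹)
    substrate + reagent + free catalyst ⇌ product + free catalyst, rate k2*[substrate]*[reagent]*[free catalyst] forward; the back reaction follows from the equilibrium constant (K = 51.0 L mol⁻¹, k = 97000 L² mol⁻² s⁻¹, Ea = 9.00 kJ mol⁻¹, ΔH = −65.0 kJ mol⁻¹)
    free catalyst + impurity → spent catalyst A (k = 87000 L mol⁻¹ s⁻¹, Ea = 13.0 kJ mol⁻¹)
    (constants at 5 °C)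

Grey's reach at the end is 0.602, which makes a reach per usable µM of 0.0320 µM⁻¹, more than Monday's 0.0226 µM⁻¹. Blue's reach is 2.58. The neighbouring flask is blue with 28 mM of reagent, the same catalyst and temperature, so its reach should shrink with the excess to 0.561, which means 80.8 % product. That flask gives 83.3 %, with 17 % of its substrate left.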